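## Retrosynthetic overview

1. Endgame on ring B: C6=C7 by ketone dehydrogenation and the C7 side chain by aldol with acetone; the C3/C4 esters come from a 3α,4α-diol made by α-face dihydroxylation of a trans-fused Δ3-octal-8-one.
2. Ring A: ring-closing metathesis (C3=C4) of a cyclohexanone carrying trans butenyl (on C10) and isopropenyl (on C5) groups; the butenyl group comes from an aldehyde by Wittig methylenation.
3. Key bond C1–C10: a tertiary β-keto radical at C10 (the β-carbon of the C8 ketone, released by one-electron ring opening of a 1-siloxybicyclo[3.1.0]hexane) adds to the β-carbon of acrolein. The same event expands the cyclopentane to ring B and sets the quaternary centre anti to C5.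
4. The bicycle comes from Simmons–Smith cyclopropanation of the silyl enol ether trapped after a catalytic asymmetric conjugate addition of isopropenyl to 2-methylcyclopent-2-enone (sets C5, the only catalyst-controlled centre).
5. Ring order: five-membered ring (bought) → ring B (one-carbon ring expansion) → ring A (metathesis).

Assumption: carbon building blocks are numbered as starting materials; small auxiliary reagents that transfer atoms are given by name and SMILES on the reagent line. Atom labels C1–C15 are eudesmane numbering of the target (C8 ketone, C10 angular-methyl carbon, C3/C4 ester carbons).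

## Route

Step 1
Reactants: 1 2-methylcyclopent-2-en-1-one; 2 isopropenylmagnesium bromide
Product: 4 trimethyl{[(3S)-2-methyl-3-(prop-1-en-2-yl)cyclopent-1-en-1-yl]oxy}silane, via bromomagnesium enolate 3 (not isolated)
Conditions: CuBr·SMe2 (5 mol%), (R)-1-[(S)-2-(diphenylphosphino)ferrocenyl]ethyldicyclohexylphosphine (6 mol%; ligand enantiomer chosen to give 3S), t-BuOMe, −78 °C; then TMSCl, Et3N, DMPU, −78 → 0 °C
Reagents that add atoms: chlorotrimethylsilane, C[Si](C)(C)Cl
Why: Copper-catalysed asymmetric conjugate addition of the alkenyl Grignard reagent sets the C5 stereocentre under control of the chiral diphosphine–copper complex, and O-silylation of the regiodefined magnesium enolate fixes the tetrasubstituted enol ether (C8=C10) needed next.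

Step 2
Reactants: 4 trimethyl{[(3S)-2-methyl-3-(prop-1-en-2-yl)cyclopent-1-en-1-yl]oxy}silane
Product: 5 trimethyl{[(1R,4S,5S)-5-methyl-4-(prop-1-en-2-yl)bicyclo[3.1.0]hexan-1-yl]oxy}silane
Conditions: CH2I2, Zn–Cu couple, Et2O, reflux; pyridine, filter
Reagents that add atoms: diiodomethane, ICI
Why: Simmons–Smith cyclopropanation is much faster on the electron-rich silyl enol ether than on the 1,1-disubstituted alkene and occurs anti to the isopropenyl group (this cyclopropane stereochemistry is erased in step 3); the new CH2 becomes C9.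

Step 3
Reactants: 5 trimethyl{[(1R,4S,5S)-5-methyl-4-(prop-1-en-2-yl)bicyclo[3.1.0]hexan-1-yl]oxy}silane; 6 acrolein
Product: 7 3-[(1R,2S)-1-methyl-5-oxo-2-(prop-1-en-2-yl)cyclohexyl]propanal
Conditions: 6 (3 equiv), 9-mesityl-10-methylacridinium tetrafluoroborate (5 mol%), 2,6-lutidine (20 mol%), MeOH (5 equiv), MeCN, 450 nm LEDs, rt
Reagents that add atoms: none
Why: Proposed new method: photoinduced one-electron oxidation of the siloxycyclopropane gives a radical cation whose internal C–C bond cleaves (strain release, tertiary radical) to the ring-expanded 3-oxocyclohexyl radical at C10, which undergoes Giese addition to acrolein anti to the neighbouring isopropenyl group to set the quaternary centre (R), after which back electron transfer from the acridinyl radical and protonation give the aldehyde while methanol takes up the silyl group; the closest known reaction types are the Ito–Saegusa FeCl3 ring expansion of 1-siloxybicyclo[n.1.0]alkanes, photoinduced-electron-transfer ring opening of bicyclic cyclopropyl silyl ethers, and Giese additions of cyclopropanol-derived β-keto radicals.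

Step 4
Reactants: 7 3-[(1R,2S)-1-methyl-5-oxo-2-(prop-1-en-2-yl)cyclohexyl]propanal
Product: 8 (3R,4S)-3-(but-3-en-1-yl)-3-methyl-4-(prop-1-en-2-yl)cyclohexan-1-one
Conditions: [Ph3PCH3]Br, KN(SiMe3)2 (1.05 equiv each), THF, −78 → 0 °C
Reagents that add atoms: methyltriphenylphosphonium bromide, C[P+](c1ccccc1)(c1ccccc1)c1ccccc1.[Br-]
Why: Wittig methylenation with one equivalent of the non-stabilised ylide at low temperature takes the unhindered aldehyde far faster than the ring ketone and touches no stereocentre.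

Step 5
Reactants: 8 (3R,4S)-3-(but-3-en-1-yl)-3-methyl-4-(prop-1-en-2-yl)cyclohexan-1-one
Product: 9 (4aR,8aR)-5,8a-dimethyl-3,4,4a,7,8,8a-hexahydronaphthalen-2(1H)-one
Conditions: second-generation Grubbs catalyst (H2IMes)(PCy3)Cl2Ru=CHPh (3 mol%), CH2Cl2, 40 °C
Reagents that add atoms: none
Why: Ring-closing metathesis between the terminal and the 1,1-disubstituted alkene closes ring A as the trisubstituted cyclohexene (C3=C4), driven by loss of ethene, with the trans ring fusion already fixed at C5 and C10.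

Step 6
Reactants: 9 (4aR,8aR)-5,8a-dimethyl-3,4,4a,7,8,8a-hexahydronaphthalen-2(1H)-one
Product: 10 (4aR,5S,6R,8aR)-5,6-dihydroxy-5,8a-dimethyloctahydronaphthalen-2(1H)-one
Conditions: OsO4 (2 mol%), NMO, acetone/H2O (4:1), 0 °C → rt
Reagents that add atoms: osmium tetroxide (catalytic carrier), O=[Os](=O)(=O)=O; N-methylmorpholine N-oxide, C[N+]1([O-])CCOCC1; water, O
Why: Upjohn syn-dihydroxylation occurs on the α face, opposite the axial angular methyl group, and gives the 3α,4α-cis-diol with the C4 methyl β.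

Step 7
Reactants: 10 (4aR,5S,6R,8aR)-5,6-dihydroxy-5,8a-dimethyloctahydronaphthalen-2(1H)-one; 11 angelic acid
Product: 12 (1S,2R,4aR,8aR)-1-hydroxy-1,4a-dimethyl-6-oxodecahydronaphthalen-2-yl (2Z)-2-methylbut-2-enoate
Conditions: 11, 2,4,6-Cl3C6H2COCl, Et3N, toluene, rt; then 10, toluene, 80 °C
Reagents that add atoms: none
Why: Yamaguchi-type mixed-anhydride esterification acylates only the secondary C3 hydroxyl (the tertiary C4 hydroxyl is inert), and heating without a nucleophilic catalyst keeps the Z (angelate) geometry.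

Step 8
Reactants: 12 (1S,2R,4aR,8aR)-1-hydroxy-1,4a-dimethyl-6-oxodecahydronaphthalen-2-yl (2Z)-2-methylbut-2-enoate
Product: 13 (1S,2R,4aR,8aR)-1-acetoxy-1,4a-dimethyl-6-oxodecahydronaphthalen-2-yl (2Z)-2-methylbut-2-enoate
Conditions: Ac2O, Sc(OTf)3 (5 mol%), MeCN, −20 °C
Reagents that add atoms: acetic anhydride, CC(=O)OC(C)=O
Why: Lewis-acid-catalysed acetylation esterifies the hindered tertiary alcohol at low temperature without elimination, and C4 keeps its configuration because the C–O bond is not broken.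

Step 9
Reactants: 13 (1S,2R,4aR,8aR)-1-acetoxy-1,4a-dimethyl-6-oxodecahydronaphthalen-2-yl (2Z)-2-methylbut-2-enoate; 14 acetone
Product: 15 (1S,2R,4aR,8aR)-1-acetoxy-7-(2-hydroxypropan-2-yl)-1,4a-dimethyl-6-oxodecahydronaphthalen-2-yl (2Z)-2-methylbut-2-enoate
Conditions: LiN(SiMe3)2 (1.05 equiv), THF, −78 °C; 14 (5 equiv), −78 °C; AcOH quench
Reagents that add atoms: none
Why: Kinetic lithium enolate formation takes place at C7, the ketone α-carbon remote from the quaternary centre (the ketone is far more acidic than the two esters), and the directed aldol addition to acetone installs the 2-hydroxypropan-2-yl group, the new C7 centre being removed in step 10.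

Step 10
Reactants: 15 (1S,2R,4aR,8aR)-1-acetoxy-7-(2-hydroxypropan-2-yl)-1,4a-dimethyl-6-oxodecahydronaphthalen-2-yl (2Z)-2-methylbut-2-enoate
Product: 16 (1S,2R,4aR,8aR)-1-acetoxy-7-(2-hydroxypropan-2-yl)-1,4a-dimethyl-6-oxo-1,2,3,4,4a,5,6,8a-octahydronaphthalen-2-yl (2Z)-2-methylbut-2-enoate
Conditions: IBX, 4-methoxypyridine N-oxide, DMSO, rt → 40 °C
Reagents that add atoms: none
Why: IBX-mediated α,β-dehydrogenation of the ketone can only occur between C7 and C6, because the other α-carbon (C9) has no β-hydrogen at quaternary C10, so the conjugated enone of the target forms without touching the tertiary alcohol or the esters.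

## Compound list

1 | 2-methylcyclopent-2-en-1-one | CC1=CCCC1=O | starting material
2 | isopropenylmagnesium bromide | C=C(C)[Mg]Br | starting material
3 | bromomagnesium (3S)-2-methyl-3-(prop-1-en-2-yl)cyclopent-1-en-1-olate | C=C(C)[C@@H]1CCC(O[Mg]Br)=C1C | intermediate
4 | trimethyl{[(3S)-2-methyl-3-(prop-1-en-2-yl)cyclopent-1-en-1-yl]oxy}silane | C=C(C)[C@@H]1CCC(O[Si](C)(C)C)=C1C | intermediate
5 | trimethyl{[(1R,4S,5S)-5-methyl-4-(prop-1-en-2-yl)bicyclo[3.1.0]hexan-1-yl]oxy}silane | C=C(C)[C@@H]1CC[C@@]2(O[Si](C)(C)C)C[C@@]12C | intermediate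
6 | acrolein | C=CC=O | starting material
7 | 3-[(1R,2S)-1-methyl-5-oxo-2-(prop-1-en-2-yl)cyclohexyl]propanal | O=CCC[C@]1(C)CC(=O)CC[C@H]1C(C)=C | intermediate
8 | (3R,4S)-3-(but-3-en-1-yl)-3-methyl-4-(prop-1-en-2-yl)cyclohexan-1-one | C=CCC[C@]1(C)CC(=O)CC[C@H]1C(C)=C | intermediate
9 | (4aR,8aR)-5,8a-dimethyl-3,4,4a,7,8,8a-hexahydronaphthalen-2(1H)-one | CC1=CCC[C@]2(C)CC(=O)CC[C@@H]12 | intermediate
10 | (4aR,5S,6R,8aR)-5,6-dihydroxy-5,8a-dimethyloctahydronaphthalen-2(1H)-one | O[C@@H]1CC[C@]2(C)CC(=O)CC[C@H]2[C@]1(C)O | intermediate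
11 | angelic acid, (2Z)-2-methylbut-2-enoic acid | C/C=C(/C)C(=O)O | starting material
12 | (1S,2R,4aR,8aR)-1-hydroxy-1,4a-dimethyl-6-oxodecahydronaphthalen-2-yl (2Z)-2-methylbut-2-enoate | C/C=C(/C)C(=O)O[C@@H]1CC[C@]2(C)CC(=O)CC[C@H]2[C@]1(C)O | intermediate
13 | (1S,2R,4aR,8aR)-1-acetoxy-1,4a-dimethyl-6-oxodecahydronaphthalen-2-yl (2Z)-2-methylbut-2-enoate | C/C=C(/C)C(=O)O[C@@H]1CC[C@]2(C)CC(=O)CC[C@H]2[C@]1(C)OC(C)=O | intermediate
14 | acetone | CC(C)=O | starting material
15 | (1S,2R,4aR,8aR)-1-acetoxy-7-(2-hydroxypropan-2-yl)-1,4a-dimethyl-6-oxodecahydronaphthalen-2-yl (2Z)-2-methylbut-2-enoate (C7 epimers) | C/C=C(/C)C(=O)O[C@@H]1CC[C@]2(C)CC(=O)C(C(C)(C)O)C[C@H]2[C@]1(C)OC(C)=O | intermediate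
16 | (1S,2R,4aR,8aR)-1-acetoxy-7-(2-hydroxypropan-2-yl)-1,4a-dimethyl-6-oxo-1,2,3,4,4a,5,6,8a-octahydronaphthalen-2-yl (2Z)-2-methylbut-2-enoate | C/C=C(/C)C(=O)O[C@@H]1CC[C@]2(C)CC(=O)C(C(C)(C)O)=C[C@H]2[C@]1(C)OC(C)=O | target

## Step count and risks

Total steps: 10. Longest linear sequence: 10 (from 1).

**Step 3 (the key ring-expanding radical addition).** It is a new combination, and the regiochemistry of ring opening, the acrolein addition and the anti selectivity at C10 are all untested on this substrate. Fallback from 5: FeCl3 in DMF at 0 °C gives (4S)-3-chloro-3-methyl-4-(prop-1-en-2-yl)cyclohexan-1-one F2. NaOAc in hot MeOH then removes HCl to give (4S)-3-methyl-4-(prop-1-en-2-yl)cyclohex-2-en-1-one F3. Copper-catalysed 1,4-addition of [2-(1,3-dioxolan-2-yl)ethyl]magnesium bromide (CuBr·SMe2 10 mol%, THF, −40 °C, aqueous NH4Cl), anti to the C4 substituent, gives (3R,4S)-3-[2-(1,3-dioxolan-2-yl)ethyl]-3-methyl-4-(prop-1-en-2-yl)cyclohexan-1-one F4. Mild acid hydrolysis (1 M HCl, acetone, rt) returns to the route at 7.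

**Step 1 (rate and enantioselectivity).** An α-substituted enone with an alkenyl Grignard reagent is a demanding case for copper catalysis. Fallback from 1: rhodium-catalysed asymmetric 1,4-addition ([RhCl(cod)]2, BINAP enantiomer chosen for the same facial sense, potassium isopropenyltrifluoroborate, KOH, dioxane/H2O, 90 °C) gives (3R)-2-methyl-3-(prop-1-en-2-yl)cyclopentan-1-one F1 as C2 epimers (same spatial arrangement at C3 as in 4; only the descriptor changes). Equilibrating silylation (TMSCl, NaI, Et3N, MeCN) then gives the more substituted enol ether and returns to the route at 4.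

**Step 10 (dehydrogenation).** Enolisation must occur towards the hindered C7, and retro-aldol or dehydration may compete. Fallback from 15: MsCl with excess Et3N (CH2Cl2, 0 °C → rt) dehydrates the aldol to (1S,2R,4aR,8aR)-1-acetoxy-1,4a-dimethyl-6-oxo-7-(propan-2-ylidene)decahydronaphthalen-2-yl (2Z)-2-methylbut-2-enoate F5. Photo-oxygenation (O2, tetraphenylporphyrin, visible light, CH2Cl2, 0 °C) is a singlet-oxygen ene reaction that takes the ring C6 hydrogen geminal to the carbonyl and gives (1S,2R,4aR,8aR)-1-acetoxy-7-(2-hydroperoxypropan-2-yl)-1,4a-dimethyl-6-oxo-1,2,3,4,4a,5,6,8a-octahydronaphthalen-2-yl (2Z)-2-methylbut-2-enoate F6. PPh3 reduces the hydroperoxide and returns to the route at 16.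

## Further compounds

F1 | step 1 | (3R)-2-methyl-3-(prop-1-en-2-yl)cyclopentan-1-one (C2 epimers) | C=C(C)[C@@H]1CCC(=O)C1C
F2 | step 3 | (4S)-3-chloro-3-methyl-4-(prop-1-en-2-yl)cyclohexan-1-one (C3 epimers) | C=C(C)[C@@H]1CCC(=O)CC1(C)Cl
F3 | step 3 | (4S)-3-methyl-4-(prop-1-en-2-yl)cyclohex-2-en-1-one | C=C(C)[C@@H]1CCC(=O)C=C1C
F4 | step 3 | (3R,4S)-3-[2-(1,3-dioxolan-2-yl)ethyl]-3-methyl-4-(prop-1-en-2-yl)cyclohexan-1-one | C1COC(O1)CC[C@]2(C)CC(=O)CC[C@H]2C(C)=C
F5 | step 10 | (1S,2R,4aR,8aR)-1-acetoxy-1,4a-dimethyl-6-oxo-7-(propan-2-ylidene)decahydronaphthalen-2-yl (2Z)-2-methylbut-2-enoate | C/C=C(/C)C(=O)O[C@@H]1CC[C@]2(C)CC(=O)C(=C(C)C)C[C@H]2[C@]1(C)OC(C)=O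
F6 | step 10 | (1S,2R,4aR,8aR)-1-acetoxy-7-(2-hydroperoxypropan-2-yl)-1,4a-dimethyl-6-oxo-1,2,3,4,4a,5,6,8a-octahydronaphthalen-2-yl (2Z)-2-methylbut-2-enoate | C/C=C(/C)C(=O)O[C@@H]1CC[C@]2(C)CC(=O)C(C(C)(C)OO)=C[C@H]2[C@]1(C)OC(C)=O
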